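**Retrosynthetic overview**

- The target is a diester of an unsymmetrical C10 diacid with two identical amino alcohol units. Both C6–O bonds are cut last, with inversion at C6, giving the diacid (from geranyl acetate) and the 6-epimeric amino alcohol.
- The amino alcohol comes from a cis-fused lactam, obtained by hydrogenating a C4=C4a unsaturated lactam. That lactam arises by reductive aldol closure of the C4–C4a bond followed by dehydration.
- The aldol substrate, a cyclopentanone carrying an N-methylacrylamide on the C1 methylene, is cut at C7–CH3 and C7a–C1 into a 4-silyloxycyclopentenone, a methyl cuprate and an N-acyliminium ion.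
- The strategy rests on the three contiguous stereocentres C6 (oxygen), C7 (methyl) and C7a (bearing C1) on the cyclopentane ring of the cyclopenta[c]pyridine. In the target the oxygen is cis to the methyl and C1 is trans to it.
- Ring order: the cyclopentane is bought with the enone; the piperidine ring (N2, C1, C3, C4, C4a, C7a) is closed afterwards.

Key step: step 2

Remarks on the chemistry: positions are numbered as in cyclopenta[c]pyridine throughout, also for monocyclic intermediates. The C4 configuration drawn for the aldol product and its mesylate is the expected one; it is erased by the dehydration and does not affect the route. The diacid has two different ends, but both are esterified by the same alcohol, so they need not be told apart.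

**Route**

Step 1
Reactants: 1 N-methylacrylamide; 2 chloromethyl methyl ether
Product: 3 N-(methoxymethyl)-N-methylacrylamide
Conditions: NaH, THF, 0 °C (trace BHT); then 2, 0 °C → rt
Reagents that add atoms: none
Why: N-alkylation of the sodium salt of a secondary amide by the reactive chloromethyl ether is a standard amide N-alkoxymethylation, and at 0 °C with a radical inhibitor the acrylamide should not polymerise.

Step 2
Reactants: 4 (S)-4-(tert-butyldimethylsilyloxy)cyclopent-2-en-1-one; 3 N-(methoxymethyl)-N-methylacrylamide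
Product: 7 N-{[(1R,2S,3S)-3-(tert-butyldimethylsilyloxy)-2-methyl-5-oxocyclopentyl]methyl}-N-methylacrylamide, via silyl enol ether 5 (not isolated), via N-acyliminium triflate 6 (not isolated)
Conditions: CuI, MeLi (2 equiv), Et2O, 0 °C; TMSCl, then 4, THF, −78 °C; Et3N, pentane, filtration, evaporation; then 3, TMSOTf (0.3 equiv), CH2Cl2, −78 → −40 °C; aq. NaHCO3
Reagents that add atoms: methyllithium [Li]C; lithium dimethylcuprate [Li+].C[Cu-]C; chlorotrimethylsilane C[Si](C)(C)Cl; trimethylsilyl trifluoromethanesulfonate C[Si](C)(C)OS(=O)(=O)C(F)(F)F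
Why: Me2CuLi (monovalent copper, formed in the flask from MeLi and CuI) adds its methyl group to C7 of enone 4 in a 1,4 sense and TMSCl traps the enolate at once as silyl enol ether 5, so the enolate stays fixed between C4a and C7a and cannot migrate towards C5, where loss of the C6 silyloxy group would follow. TMSOTf then ionises N,O-acetal 3 to N-acyliminium triflate 6, and 5 attacks its methylene carbon through C7a in a Mukaiyama–Mannich-type amidoalkylation; the closest known reaction types are the tandem cuprate addition–enolate trapping of 4-silyloxycyclopentenones and the α-amidoalkylation of silyl enol ethers. No ring is closed; the two new bonds are C7–CH3 and C7a–C1. The C7 stereocentre is controlled by the C6 silyloxy group, which shields its own face so that the methyl group enters anti to it. The C7a stereocentre is controlled by the new C7 methyl group, which sends the iminium ion to the opposite face, and because C7a remains enolisable the trans,trans ketone is also the thermodynamic product. The step needs site selectivity for C7a over C5 and for the iminium carbon over the acrylamide terminus; the regiodefined silyl enol ether and the higher electrophilicity of the cationic CH2=N carbon at low temperature should secure both.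

Step 3
Reactants: 7 N-{[(1R,2S,3S)-3-(tert-butyldimethylsilyloxy)-2-methyl-5-oxocyclopentyl]methyl}-N-methylacrylamide
Product: 8 (4S,4aS,6S,7S,7aR)-6-(tert-butyldimethylsilyloxy)-4a-hydroxy-2,4,7-trimethyloctahydro-3H-cyclopenta[c]pyridin-3-one
Conditions: [(Ph3P)CuH]6 (0.2 equiv, 1.2 equiv of hydride), toluene–THF, −40 → 0 °C; aq. NH4Cl
Reagents that add atoms: none
Why: copper hydride (monovalent copper) reduces the acrylamide in a 1,4 sense and the copper amide enolate adds to the C4a ketone (intramolecular reductive aldol cyclisation, known for N-(3-oxoalkyl)acrylamides), the short tether on C7a forcing attack from its own face so that the ring should be cis-fused, with a chair-like Zimmerman–Traxler arrangement of the Z-enolate placing the C4 methyl cis to the hydroxyl.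

Step 4
Reactants: 8 (4S,4aS,6S,7S,7aR)-6-(tert-butyldimethylsilyloxy)-4a-hydroxy-2,4,7-trimethyloctahydro-3H-cyclopenta[c]pyridin-3-one
Product: 10 (6S,7S,7aS)-6-(tert-butyldimethylsilyloxy)-2,4,7-trimethyl-1,2,5,6,7,7a-hexahydro-3H-cyclopenta[c]pyridin-3-one, via tertiary mesylate 9 (not isolated)
Conditions: MsCl, Et3N, DMAP (cat.), CH2Cl2, 0 °C; then DBU, rt → 40 °C
Reagents that add atoms: methanesulfonyl chloride CS(=O)(=O)Cl (in 9 only)
Why: mesylation of the tertiary alcohol through sulfene followed by base-induced anti elimination (aldol dehydration) should give the conjugated tetrasubstituted C4=C4a alkene, because H-4 is the acidic β-hydrogen and is anti-periplanar to the leaving group while H-7a is syn to it, and the two stereocentres lost (C4, C4a) are reset in step 5.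

Step 5
Reactants: 10 (6S,7S,7aS)-6-(tert-butyldimethylsilyloxy)-2,4,7-trimethyl-1,2,5,6,7,7a-hexahydro-3H-cyclopenta[c]pyridin-3-one
Product: 11 (4R,4aR,6S,7S,7aR)-6-(tert-butyldimethylsilyloxy)-2,4,7-trimethyloctahydro-3H-cyclopenta[c]pyridin-3-one
Conditions: H2 (10 bar), PtO2, EtOAc, rt
Reagents that add atoms: none
Why: heterogeneous catalytic hydrogenation adds both hydrogens to one face of the C4=C4a alkene, and the face carrying H-7a lies opposite the bulky C6 silyloxy group, whose shielding should outweigh that of the small C7 methyl on the delivery face, so H-4, H-4a and H-7a should end up mutually cis (cis-fused lactam with the C4 configuration of the target).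

Step 6
Reactants: 11 (4R,4aR,6S,7S,7aR)-6-(tert-butyldimethylsilyloxy)-2,4,7-trimethyloctahydro-3H-cyclopenta[c]pyridin-3-one
Product: 12 (4R,4aS,6S,7S,7aR)-6-(tert-butyldimethylsilyloxy)-2,4,7-trimethyloctahydro-1H-cyclopenta[c]pyridine
Conditions: LiAlH4, THF, reflux; aq. NaOH work-up
Reagents that add atoms: none
Why: LiAlH4 reduction of a tertiary lactam to the tertiary amine is standard, changes no stereocentre (the descriptor at C4a changes only through ligand priorities) and leaves the silyl ether intact.

Step 7
Reactants: 12 (4R,4aS,6S,7S,7aR)-6-(tert-butyldimethylsilyloxy)-2,4,7-trimethyloctahydro-1H-cyclopenta[c]pyridine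
Product: 13 (4R,4aS,6S,7S,7aR)-2,4,7-trimethyloctahydro-1H-cyclopenta[c]pyridin-6-ol (C6 hydroxyl trans to the C7 methyl)
Conditions: Bu4NF, THF, rt → 50 °C; acid–base extraction
Reagents that add atoms: none
Why: fluoride-induced cleavage of the silyl ether (desilylation) frees the C6 alcohol with retention of configuration.

Step 8
Reactants: 14 geranyl acetate
Product: 15 (2E,6E)-8-hydroxy-3,7-dimethylocta-2,6-dien-1-yl acetate
Conditions: SeO2 (0.1 equiv), t-BuOOH, salicylic acid (cat.), CH2Cl2, rt
Reagents that add atoms: selenium dioxide O=[Se]=O (catalytic oxygen carrier); tert-butyl hydroperoxide CC(C)(C)OO (terminal oxygen source)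
Why: allylic oxidation with catalytic SeO2 and t-BuOOH (ene reaction then 2,3-sigmatropic shift) is selective for the E-methyl group of the terminal trisubstituted alkene of geranyl esters and should keep both alkene geometries.

Step 9
Reactants: 15 (2E,6E)-8-hydroxy-3,7-dimethylocta-2,6-dien-1-yl acetate
Product: 16 (2E,6E)-2,6-dimethylocta-2,6-diene-1,8-diol
Conditions: K2CO3 (cat.), MeOH, rt
Reagents that add atoms: none
Why: base-catalysed transesterification (methanolysis) removes the acetate without touching the alkenes.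

Step 10
Reactants: 16 (2E,6E)-2,6-dimethylocta-2,6-diene-1,8-diol
Product: 17 (2E,6E)-2,6-dimethylocta-2,6-dienedial
Conditions: MnO2 (excess), CH2Cl2, rt
Reagents that add atoms: none
Why: MnO2 oxidises both allylic alcohols to the conjugated aldehydes under neutral heterogeneous conditions that should not isomerise the E alkenes.

Step 11
Reactants: 17 (2E,6E)-2,6-dimethylocta-2,6-dienedial
Product: 18 (2E,6E)-2,6-dimethylocta-2,6-dienedioic acid
Conditions: NaClO2, NaH2PO4, 2-methylbut-2-ene, t-BuOH–H2O, 0 °C → rt
Reagents that add atoms: sodium chlorite [Na+].[O-]Cl=O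
Why: Pinnick oxidation converts both enals to the acids, with 2-methylbut-2-ene scavenging HOCl so that the trisubstituted alkenes should survive.

Step 12
Reactants: 13 (4R,4aS,6S,7S,7aR)-2,4,7-trimethyloctahydro-1H-cyclopenta[c]pyridin-6-ol (2.2 equiv); 18 (2E,6E)-2,6-dimethylocta-2,6-dienedioic acid
Product: 19 bis[(4R,4aS,6R,7S,7aR)-2,4,7-trimethyloctahydro-1H-cyclopenta[c]pyridin-6-yl] (2E,6E)-2,6-dimethylocta-2,6-dienedioate
Conditions: PPh3, DIAD, THF, 0 °C → rt
Reagents that add atoms: none
Why: in this twofold Mitsunobu esterification each carboxylate of 18 displaces the oxyphosphonium derivative of alcohol 13 in an SN2 reaction, which inverts C6 from S to R and places the ester oxygen cis to the C7 methyl as the target requires, the tertiary amine being a spectator.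

**Compound list**

1 | N-methylacrylamide | C=CC(=O)NC | starting material
2 | chloromethyl methyl ether | COCCl | starting material
3 | N-(methoxymethyl)-N-methylacrylamide | C=CC(=O)N(C)COC | intermediate
4 | (S)-4-(tert-butyldimethylsilyloxy)cyclopent-2-en-1-one | CC(C)(C)[Si](C)(C)O[C@H]1CC(=O)C=C1 | starting material
5 | tert-butyldimethyl{[(1S,2S)-2-methyl-4-(trimethylsilyloxy)cyclopent-3-en-1-yl]oxy}silane (silyl enol ether, methyl trans to the silyloxy group) | CC(C)(C)[Si](C)(C)O[C@H]1CC(O[Si](C)(C)C)=C[C@@H]1C | intermediate (not isolated)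
6 | N-acryloyl-N-methylmethyleneiminium trifluoromethanesulfonate | C=CC(=O)[N+](C)=C.[O-]S(=O)(=O)C(F)(F)F | intermediate (not isolated)
7 | N-{[(1R,2S,3S)-3-(tert-butyldimethylsilyloxy)-2-methyl-5-oxocyclopentyl]methyl}-N-methylacrylamide (all-trans) | CC(C)(C)[Si](C)(C)O[C@H]1CC(=O)[C@@H](CN(C)C(=O)C=C)[C@@H]1C | intermediate
8 | (4S,4aS,6S,7S,7aR)-6-(tert-butyldimethylsilyloxy)-4a-hydroxy-2,4,7-trimethyloctahydro-3H-cyclopenta[c]pyridin-3-one (cis-fused) | CC(C)(C)[Si](C)(C)O[C@H]1C[C@]2(O)[C@@H](CN(C)C(=O)[C@H]2C)[C@@H]1C | intermediate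
9 | (4S,4aS,6S,7S,7aR)-6-(tert-butyldimethylsilyloxy)-2,4,7-trimethyl-3-oxooctahydro-1H-cyclopenta[c]pyridin-4a-yl methanesulfonate | CC(C)(C)[Si](C)(C)O[C@H]1C[C@]2(OS(C)(=O)=O)[C@@H](CN(C)C(=O)[C@H]2C)[C@@H]1C | intermediate (not isolated)
10 | (6S,7S,7aS)-6-(tert-butyldimethylsilyloxy)-2,4,7-trimethyl-1,2,5,6,7,7a-hexahydro-3H-cyclopenta[c]pyridin-3-one | CC(C)(C)[Si](C)(C)O[C@H]1CC2=C(C)C(=O)N(C)C[C@H]2[C@@H]1C | intermediate
11 | (4R,4aR,6S,7S,7aR)-6-(tert-butyldimethylsilyloxy)-2,4,7-trimethyloctahydro-3H-cyclopenta[c]pyridin-3-one (H-4, H-4a, H-7a cis) | CC(C)(C)[Si](C)(C)O[C@H]1C[C@@H]2[C@@H](CN(C)C(=O)[C@@H]2C)[C@@H]1C | intermediate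
12 | (4R,4aS,6S,7S,7aR)-6-(tert-butyldimethylsilyloxy)-2,4,7-trimethyloctahydro-1H-cyclopenta[c]pyridine | CC(C)(C)[Si](C)(C)O[C@H]1C[C@@H]2[C@@H](CN(C)C[C@@H]2C)[C@@H]1C | intermediate
13 | (4R,4aS,6S,7S,7aR)-2,4,7-trimethyloctahydro-1H-cyclopenta[c]pyridin-6-ol | O[C@H]1C[C@@H]2[C@@H](CN(C)C[C@@H]2C)[C@@H]1C | intermediate
14 | geranyl acetate | CC(C)=CCC/C(C)=C/COC(C)=O | starting material
15 | (2E,6E)-8-hydroxy-3,7-dimethylocta-2,6-dien-1-yl acetate | CC(=O)OC/C=C(\C)CC/C=C(\C)CO | intermediate
16 | (2E,6E)-2,6-dimethylocta-2,6-diene-1,8-diol | OC/C=C(\C)CC/C=C(\C)CO | intermediate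
17 | (2E,6E)-2,6-dimethylocta-2,6-dienedial | O=C/C=C(\C)CC/C=C(\C)C=O | intermediate
18 | (2E,6E)-2,6-dimethylocta-2,6-dienedioic acid | OC(=O)/C=C(\C)CC/C=C(\C)C(=O)O | intermediate
19 | bis[(4R,4aS,6R,7S,7aR)-2,4,7-trimethyloctahydro-1H-cyclopenta[c]pyridin-6-yl] (2E,6E)-2,6-dimethylocta-2,6-dienedioate | C/C(=C\C(=O)O[C@@H]1C[C@@H]2[C@@H](CN(C)C[C@@H]2C)[C@@H]1C)CC/C=C(\C)C(=O)O[C@@H]1C[C@@H]2[C@@H](CN(C)C[C@@H]2C)[C@@H]1C | target

**Step count and risks**

Total steps: 12. Longest linear sequence: 8 steps (steps 1 to 7 and step 12); the diacid arm is steps 8 to 11.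

Steps most likely to fail:

1. Step 2 (three-component coupling). The acryloyl-substituted N-acyliminium ion may be consumed through its vinyl group (Michael-type attack by the silyl enol ether, cationic oligomerisation) before it is captured at the methylene carbon. Fallback: the acrylamide is masked. The fallback sets out from 3, which takes up PhSeNa (PhSeSePh, NaBH4, EtOH) in a conjugate addition to give N-(methoxymethyl)-N-methyl-3-(phenylselanyl)propanamide F1. Enone 4 is taken through the cuprate/TMSCl stage to 5 as in step 2 and amidoalkylated with F1 under TMSOTf to give N-{[(1R,2S,3S)-3-(tert-butyldimethylsilyloxy)-2-methyl-5-oxocyclopentyl]methyl}-N-methyl-3-(phenylselanyl)propanamide F2. Oxidation with NaIO4 (NaHCO3, aq. THF–MeOH, rt) and syn elimination of the selenoxide would unveil the acrylamide, and the route is rejoined at 7.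

2. Step 5 (hydrogenation). Hydrogen may be delivered to the wrong face of the tetrasubstituted alkene, or the reduction may be slow enough for the double bond to migrate towards C7a. Fallback: a hydroxyl-directed hydrogenation after early inversion of C6, setting out from 10. Desilylation (Bu4NF, THF) would give (6S,7S,7aS)-6-hydroxy-2,4,7-trimethyl-1,2,5,6,7,7a-hexahydro-3H-cyclopenta[c]pyridin-3-one F3. Mitsunobu inversion with 4-nitrobenzoic acid (PPh3, DIAD) would give (6R,7S,7aS)-2,4,7-trimethyl-3-oxo-2,3,5,6,7,7a-hexahydro-1H-cyclopenta[c]pyridin-6-yl 4-nitrobenzoate F4. Methanolysis (K2CO3, MeOH) would give (6R,7S,7aS)-6-hydroxy-2,4,7-trimethyl-1,2,5,6,7,7a-hexahydro-3H-cyclopenta[c]pyridin-3-one F5, whose hydroxyl lies on the face of H-7a. Hydrogenation with [Ir(cod)(PCy3)(py)]PF6 (H2, CH2Cl2) should then be steered to that face by the homoallylic hydroxyl and give (4R,4aR,6R,7S,7aR)-6-hydroxy-2,4,7-trimethyloctahydro-3H-cyclopenta[c]pyridin-3-one F6. LiAlH4 reduction would give (4R,4aS,6R,7S,7aR)-2,4,7-trimethyloctahydro-1H-cyclopenta[c]pyridin-6-ol F7, which already has the C6 configuration of the target. Esterification of F7 (2.2 equiv) with 18 with retention (EDC·HCl, DMAP, CH2Cl2, Steglich conditions) comes back to the route at 19.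

3. Step 12 (double Mitsunobu). The oxyphosphonium intermediate of the hindered secondary alcohol may eliminate to a cyclopentene, the reaction may stall at the monoester, or acyl transfer with retention may compete. Fallback: inversion is separated from ester formation. It sets out from 13. Swern oxidation ((COCl)2, DMSO, Et3N, −78 °C) would give (4R,4aS,7S,7aR)-2,4,7-trimethyloctahydro-6H-cyclopenta[c]pyridin-6-one F8. Reduction with LiBH(s-Bu)3 (THF, −78 °C) should deliver hydride anti to the adjacent C7 methyl and give (4R,4aS,6R,7S,7aR)-2,4,7-trimethyloctahydro-1H-cyclopenta[c]pyridin-6-ol F7. Steglich esterification of F7 with 18 (EDC·HCl, DMAP, CH2Cl2), now with retention, comes back to the route at 19.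

Further compounds

F1 | step 2 | N-(methoxymethyl)-N-methyl-3-(phenylselanyl)propanamide | COCN(C)C(=O)CC[Se]c1ccccc1
F2 | step 2 | N-{[(1R,2S,3S)-3-(tert-butyldimethylsilyloxy)-2-methyl-5-oxocyclopentyl]methyl}-N-methyl-3-(phenylselanyl)propanamide | CC(C)(C)[Si](C)(C)O[C@H]1CC(=O)[C@@H](CN(C)C(=O)CC[Se]c2ccccc2)[C@@H]1C
F3 | step 5 | (6S,7S,7aS)-6-hydroxy-2,4,7-trimethyl-1,2,5,6,7,7a-hexahydro-3H-cyclopenta[c]pyridin-3-one | O[C@H]1CC2=C(C)C(=O)N(C)C[C@H]2[C@@H]1C
F4 | step 5 | (6R,7S,7aS)-2,4,7-trimethyl-3-oxo-2,3,5,6,7,7a-hexahydro-1H-cyclopenta[c]pyridin-6-yl 4-nitrobenzoate | O=C(O[C@@H]1CC2=C(C)C(=O)N(C)C[C@H]2[C@@H]1C)c1ccc(cc1)[N+](=O)[O-]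
F5 | step 5 | (6R,7S,7aS)-6-hydroxy-2,4,7-trimethyl-1,2,5,6,7,7a-hexahydro-3H-cyclopenta[c]pyridin-3-one | O[C@@H]1CC2=C(C)C(=O)N(C)C[C@H]2[C@@H]1C
F6 | step 5 | (4R,4aR,6R,7S,7aR)-6-hydroxy-2,4,7-trimethyloctahydro-3H-cyclopenta[c]pyridin-3-one | O[C@@H]1C[C@@H]2[C@@H](CN(C)C(=O)[C@@H]2C)[C@@H]1C
F7 | step 5 | (4R,4aS,6R,7S,7aR)-2,4,7-trimethyloctahydro-1H-cyclopenta[c]pyridin-6-ol | O[C@@H]1C[C@@H]2[C@@H](CN(C)C[C@@H]2C)[C@@H]1C
F8 | step 12 | (4R,4aS,7S,7aR)-2,4,7-trimethyloctahydro-6H-cyclopenta[c]pyridin-6-one | O=C1C[C@@H]2[C@@H](CN(C)C[C@@H]2C)[C@@H]1C
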